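If a flask's starting material did nothing but become target, the share of target would be 100% in delta, theta and beta alike, so I add the processes one at a time and watch that number.

| flask | starting material | first nucleophile | second nucleophile | protic impurity | temperature | remark | time |
|---|---|---|---|---|---|---|---|
| grey | 0.13 M | 0.24 M | 0.24 M | 0.020 M | 45 °C | run made earlier |  |
| amber | 0.30 M | 0.24 M | 0.24 M | 0.020 M | 65 °C | run made earlier |  |
| delta | 0.20 M | 0.240 M | 0.240 M | 0.0200 M | 80 °C |  | 3.0 d |
| theta | 0.20 M | 0.240 M | 0.240 M | 0.0200 M | 50 °C |  | 3.0 d |
| beta | 0.20 M | 0.240 M | 0.240 M | 0.0200 M |  | at 80 °C until 20 h, from then on at 50 °C | 3.0 d |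

- grey (time / d: target / %, other capture product / %, solvolysis product / %): 1.25: 22, 4, 16; 4.00: 44, 8, 30; 6.00: 47, 9, 38; 10.0: 50, 9, 41; 15.0: 54, 6, 38
- amber (time / d: target / %, other capture product / %, solvolysis product / %): 0.417: 30, 4, 58; 1.25: 35, 6, 66; 2.00: 33, 5, 63; 4.00: 30, 10, 64; 5.00: 34, 8, 61

(each reading ± 2 percentage points)

* the flask that comes out highest in share of target in all that became target or other capture product or solvolysis product, or "all alike" when all lie within 1.5 percentage points (delta / theta / beta / all alike)
* share of target in all that became target or other capture product or solvolysis product, delta
* share of target in all that became target or other capture product or solvolysis product, theta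
* share of target in all that became target or other capture product or solvolysis product, beta



The first addition is solvolysis product. In the grey run it rises along with target, so I divide the rate of one by the rate of the other, and time drops out. I assume that target needs first nucleophile and solvolysis product does not. Target gained per solvolysis product gained is then the first nucleophile present times a number belonging to the temperature, which I call the capture strength (a selectivity factor).

The last two readings give 1.32 target per solvolysis product in grey and 0.512 in amber. I take the mean first nucleophile as the charge less half of what I suppose impurity and target took: 0.195 M and 0.179 M. As readings, the strengths are 6.75 /M at 45 °C and 2.86 /M at 65 °C; the starting material differs too, but I lay the fall on temperature. Continuing that fall evenly per degree, the capture strength, target per solvolysis product per molar of first nucleophile, is 1.50 /M at 80 °C and 5.45 /M at 50 °C.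

With the first nucleophile held at its charge, the share falls from 100% to 26.5% in delta and 56.7% in theta. The next addition is the wearing of first nucleophile, which lowers its mean to 0.204 M in delta and 0.173 M in theta. The last is other capture product, 0.144 per solvolysis product in amber and 0.190 in grey. My shares become 21.1% for delta and 44.3% for theta. Amber, at 65 °C, cooler than beta's first 80 °C, read 92.0% of its charge in products by 0.417 d, earlier than beta's change at 20 h, so I set beta beside delta.

The forecast says 23% for delta, 46% for theta and 23% for beta, with theta highest, on the ground that “this looks like kinetic partitioning”. Its shares for delta and theta stand somewhat above mine, but the order is the same.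

The flasks give 23.6% for delta, 45.6% for theta and 23.6% for beta, so theta is highest.

    starting material → intermediate (k = 0.0384 /h, Ea = 115 kJ/mol)
    second nucleophile → decomposed reagent (k = 0.0498 /h, Ea = 107 kJ/mol)
    second nucleophile + intermediate → other capture product (k = 186 /M/h, Ea = 50.0 kJ/mol)
    intermediate → solvolysis product (k = 105 /h, Ea = 83.0 kJ/mol)
    first nucleophile + protic impurity → quenched reagent (k = 0.377 /M/h, Ea = 75.0 kJ/mol)
    first nucleophile + intermediate → target (k = 574 /M/h, Ea = 44.0 kJ/mol)
    (constants at 50 °C)

When beta is cooled at 20 h, its starting material stands at 0% and its intermediate at 0%, and it ends at the share of delta. The largest single effect on the gap of −22 percentage points between delta and theta is what heat does to the step from intermediate to solvolysis product: without it the gap is 20 points. In delta, my 1.50 /M times the midpoint of charge and end amount of first nucleophile, 0.206 M, gives 0.309 target per solvolysis product, beside 0.330 in the flask.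

A neighbour of beta holds 0.41 M of first nucleophile. The strength 1.50 /M gives it a share of 32.9%, and the flask computes 35.1%.

The earlier runs and the new flask stem from a simulated flask with made-up constants; noise was put on by code.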